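The synthesis rests on disconnecting the trans-decalin (rings A and B) at C4–C5 and C9–C10, the latter bond ending on C9 of the C9=C11 bridge of a bicyclo[3.2.1]octene (bridgeheads C8 and C12); this is the feature the key step exploits. In one Lewis-acid operation a C3–C4 epoxide, the E-C5=C10 alkene and a C9 vinylsilane close both rings and set C4, C5 and C10, and loss of silicon returns C9=C11. The precursor is an enantiopure bicyclic vinylsilane carrying the epoxy-diene chain on C8; C13 is held as a triethylsilyl ether, not a ketone, so that no carbonyl binds the Lewis acid and the epoxide never meets the unmasking steps.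

Key step: step 16

Assumption: atom labels C1–C20 are those of the target skeleton (C17 on C13, C18 and C19 on C4, C20 on C10; β is the face of C20) and are used for fragments too; the ketol of step 7 is taken to form as the exo (axial, hydrogen-bonded) C13 alcohol, on which steps 8 and 9 rely.

Step 1
Reactants: 1 geranyl acetate
Product: 2 (2E,6E)-8-hydroxygeranyl acetate
Conditions: SeO2 (cat.), t-BuOOH, salicylic acid (cat.), CH2Cl2, rt
Reagents that add atoms: tert-butyl hydroperoxide, CC(C)(C)OO
Why: Allylic oxidation by SeO2 (ene reaction, then [2,3]-sigmatropic shift) should take the E-methyl group (future C18) of the electron-rich terminal alkene, because the other alkene (future C5=C10) is deactivated by its allylic acetate.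

Step 2
Reactants: 2 (2E,6E)-8-hydroxygeranyl acetate
Product: 3 (2E,6S,7S)-6,7-epoxy-8-hydroxygeranyl acetate
Conditions: Ti(OiPr)4 (cat.), L-(+)-diethyl tartrate (cat.), t-BuOOH, 4 Å molecular sieves, CH2Cl2, −20 °C
Reagents that add atoms: tert-butyl hydroperoxide, CC(C)(C)OO
Why: Sharpless asymmetric epoxidation of the E allylic alcohol, in which the L-(+)-tartrate ligand sets both epoxide centres (future C3 and C4) as S by reagent control and the alkene without a free allylic hydroxyl is left alone.

Step 3
Reactants: 3 (2E,6S,7S)-6,7-epoxy-8-hydroxygeranyl acetate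
Product: 4 (2E,6S,7S)-8-(tert-butyldimethylsilyloxy)-6,7-epoxygeranyl acetate
Conditions: t-BuMe2SiCl, imidazole, DMF, 0 °C → rt
Reagents that add atoms: tert-butyldimethylsilyl chloride, CC(C)(C)[Si](C)(C)Cl
Why: Imidazole-promoted silylation of the primary alcohol, which touches no stereocentre and removes the hydroxyl that could later trigger a Payne rearrangement.

Step 4
Reactants: 4 (2E,6S,7S)-8-(tert-butyldimethylsilyloxy)-6,7-epoxygeranyl acetate
Product: 5 (2E,6S,7S)-8-(tert-butyldimethylsilyloxy)-6,7-epoxygeraniol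
Conditions: K2CO3 (cat.), MeOH, 0 °C
Reagents that add atoms: none
Why: Base-catalysed transesterification (methanolysis) of the allylic acetate, to which the epoxide and the silyl ether are inert.

Step 5
Reactants: 5 (2E,6S,7S)-8-(tert-butyldimethylsilyloxy)-6,7-epoxygeraniol
Product: 7 (2E,6S,7S)-8-(tert-butyldimethylsilyloxy)-6,7-epoxygeranyl bromide, via allylic mesylate 6 (not isolated)
Conditions: MsCl, Et3N, CH2Cl2, −40 °C; then LiBr, THF, 0 °C
Reagents that add atoms: lithium bromide, [Li+].[Br-]
Why: Mesylation followed by SN2 displacement with bromide at low temperature should give the primary allylic bromide without allylic transposition or epoxide opening.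

Step 6
Reactants: 8 cyclopentane-1,3-dione
Product: 9 2-[(phenylsulfanyl)methyl]cyclopentane-1,3-dione
Conditions: CH2O (37% aq.), PhSH, Et3N (cat.), EtOH, 50 °C
Reagents that add atoms: formaldehyde, C=O; thiophenol, Sc1ccccc1
Why: Knoevenagel condensation of the dione with formaldehyde and thia-Michael addition of thiophenol to the transient 2-methylene dione, a known three-component reaction of cyclic 1,3-diones that installs C7 with its sulfur handle.

Step 7
Reactants: 9 2-[(phenylsulfanyl)methyl]cyclopentane-1,3-dione; 10 acrolein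
Product: 12 racemic exo-ketol rac-(1R,2S,5S)-2-hydroxy-5-[(phenylsulfanyl)methyl]bicyclo[3.2.1]octane-6,8-dione, via Michael adduct 11 (not isolated)
Conditions: DABCO (cat.), MeCN, 0 °C → rt
Reagents that add atoms: none
Why: Michael addition of the acidic 2-substituted dione to acrolein and intramolecular aldol addition of a ring α-carbon (C12) to the aldehyde (C13) build the bridged ketol, in which C8 and C12 are tied together by the bicycle, the C13 hydroxyl is expected exo through the hydrogen-bonded chair, and the two enantiotopic α-carbons react equally, hence the racemate.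

Step 8
Reactants: 12 racemic exo-ketol
Product: 13 (1R,2S,5S)-2-hydroxy-5-[(phenylsulfanyl)methyl]bicyclo[3.2.1]octane-6,8-dione
Conditions: Amano lipase PS, vinyl acetate, t-BuOMe, 35 °C, stopped just past half conversion
Reagents that add atoms: none
Why: Lipase-catalysed kinetic resolution by acyl transfer, for which the empirical size rule for secondary alcohols (branched bridgehead side large, CH2 side medium) predicts acetylation of the (2R)-enantiomer, so that the (1R,2S,5S)-alcohol should be recovered.

Step 9
Reactants: 13 (1R,2S,5S)-ketol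
Product: 14 (1R,2S,5R,8R)-2,8-dihydroxy-5-[(phenylsulfanyl)methyl]bicyclo[3.2.1]octan-6-one
Conditions: Me4NBH(OAc)3, MeCN/AcOH, −35 °C
Reagents that add atoms: none
Why: Evans–Saksena hydroxyl-directed reduction, in which the borohydride bound to the axial C13 oxygen delivers hydride to the β-carbonyl C16 from the face of the three-carbon bridge, so that the new C16 hydroxyl lies anti to C13–OH and syn to the C9–C11 bridge, while the C9 ketone has no free β-hydroxyl at the outset and should survive.

Step 10
Reactants: 14 (1R,2S,5R,8R)-diol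
Product: 16 bis-silyl ketone (C13–OSiEt3, C16–OSi(t-Bu)Me2, C9 ketone, C7–SPh), via mono-triethylsilyl ether 15 (not isolated)
Conditions: Et3SiCl, imidazole, CH2Cl2, −40 °C; then t-BuMe2SiOTf, 2,6-lutidine, −40 → 0 °C
Reagents that add atoms: triethylsilyl chloride, CC[Si](CC)(CC)Cl; tert-butyldimethylsilyl triflate, CC(C)(C)[Si](C)(C)OS(=O)(=O)C(F)(F)F
Why: Stepwise silylation by steric differentiation, the chloride taking the less hindered C13 hydroxyl and the more powerful triflate then capping the C16 hydroxyl that sits on the one-carbon bridge next to the quaternary C8.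

Step 11
Reactants: 16 bis-silyl ketone
Product: 18 C9 vinyl iodide (C9(I)=C11), via hydrazone 17 (not isolated)
Conditions: N2H4·H2O, Et3N, EtOH, 80 °C; evaporation; then I2, tetramethylguanidine, THF, 0 °C
Reagents that add atoms: iodine, II
Why: Barton vinyl iodide synthesis (oxidation of the hydrazone by iodine in the presence of a guanidine base), which tolerates the hindered ketone and can place the alkene only at C9=C11 because C8 is quaternary.

Step 12
Reactants: 18 C9 vinyl iodide
Product: 20 C9 vinylsilane sulfide (C9(SiMe3)=C11), via vinyllithium 19 (not isolated)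
Conditions: t-BuLi, THF, −78 °C; then Me3SiCl, −78 → 0 °C
Reagents that add atoms: trimethylsilyl chloride, C[Si](C)(C)Cl
Why: Iodine–lithium exchange and silylation of the vinyllithium, which keeps the alkene position and puts silicon on the carbon that will later be attacked ipso.

Step 13
Reactants: 20 C9 vinylsilane sulfide
Product: 21 C9 vinylsilane sulfone (C7–SO2Ph)
Conditions: (NH4)6Mo7O24·4H2O (cat.), H2O2 (30% aq.), EtOH, 0 °C → rt
Reagents that add atoms: hydrogen peroxide, OO
Why: Molybdate-catalysed oxidation of the sulfide to the sulfone by H2O2, an oxidant system that does not epoxidise the hindered vinylsilane.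

Step 14
Reactants: 21 C9 vinylsilane sulfone; 7 (2E,6S,7S)-8-(tert-butyldimethylsilyloxy)-6,7-epoxygeranyl bromide
Product: 23 C7-sulfonyl epoxy diene (C6–C7 bond formed, C7 as a mixture of epimers), via lithiated sulfone 22 (not isolated)
Conditions: n-BuLi, THF/DMPU, −78 °C; then 7, −78 → −40 °C
Reagents that add atoms: none
Why: Alkylation of the α-sulfonyl carbanion with the primary allylic bromide (SN2) joins the two fragments at C6–C7, the allylic halide reacting far faster than the epoxide and the new C7 centre being erased in the next step.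

Step 15
Reactants: 23 C7-sulfonyl epoxy diene
Product: 24 epoxy-diene vinylsilane (cyclisation precursor; C13–OSiEt3, C16–OSi(t-Bu)Me2, C18–OSi(t-Bu)Me2)
Conditions: Na(Hg), Na2HPO4, MeOH/THF, −20 °C
Reagents that add atoms: none
Why: Reductive desulfonylation by buffered sodium amalgam (electron transfer, loss of sulfinate, protonation), conditions under which the epoxide, the alkenes, the vinylsilane and the silyl ethers should persist.

Step 16
Reactants: 24 epoxy-diene vinylsilane
Product: 25 tetracyclic 3β-alcohol (rings A and B closed; 4α-CH2OSi(t-Bu)Me2, 5α-H, 10β-CH3, C9=C11)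
Conditions: MeAlCl2 (2.5 equiv), CH2Cl2, −78 °C; then Et3N, MeOH, H2O
Reagents that add atoms: none
Why: MeAlCl2 binds the epoxide oxygen, the C4–O bond breaks as the E-C5=C10 alkene attacks C4 from the rear, the tertiary C10 cation so formed is captured by the silicon-bearing C9 on the exo face of the bicyclic alkene, and the β-silyl cation at C11 loses the Me3Si group to restore C9=C11. The closest known reaction type is the Lewis-acid epoxy-polyene cyclisation terminated by ipso substitution of a vinylsilane. Ring A closes in the 6-endo mode at both the epoxide and the alkene through a chair; ring B closes as a six-membered ring that is endo to the C5–C10 cationic unit and exo to C9=C11, through a chair-like transition state in which C10 approaches C9 perpendicular to the alkene plane between C7 and C16 and which flattens as C9 returns to sp2. C4 is set by inversion at the epoxide carbon, which puts the former E-CH2OSi group equatorial (4α), and C5 (H α) and C10 (CH3 β) follow from anti addition across the E-alkene in the chair that keeps the C3 oxygen equatorial, so the epoxide configuration alone fixes all three new centres. The step needs opening at C4 and not C3, capture of C10 by C9 ahead of proton loss, and an alkene at C9=C11 only; the tertiary, inductively retarded C4 (concerted opening), the three-atom tether from C8 and the silicon β-effect (ipso attack, no Wagner–Meerwein shift of the bicycle) secure these, while the remote enantiopure bicycle cannot influence the A/B centres.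

Step 17
Reactants: 25 tetracyclic 3β-alcohol
Product: 26 C3 O-phenyl thionocarbonate
Conditions: PhOC(S)Cl, pyridine, DMAP (cat.), CH2Cl2, rt
Reagents that add atoms: O-phenyl chlorothionoformate, S=C(Cl)Oc1ccccc1
Why: Acylation of the equatorial C3 hydroxyl to the thionocarbonate, the first half of a Barton–McCombie deoxygenation, under conditions that need no strong base.

Step 18
Reactants: 26 C3 O-phenyl thionocarbonate
Product: 27 3-deoxy tetracycle (C13–OSiEt3, C16 and C18 silyl ethers)
Conditions: Bu3SnH, AIBN (cat.), toluene, 100 °C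
Reagents that add atoms: none
Why: Barton–McCombie radical deoxygenation, in which the stannyl radical adds to the thiocarbonyl, the C3–O bond fragments and the secondary C3 radical takes hydrogen from Bu3SnH, leaving C3 as a methylene.

Step 19
Reactants: 27 3-deoxy tetracycle
Product: 28 C13 alcohol (exo hydroxyl; C16 and C18 silyl ethers kept)
Conditions: PPTS (cat.), MeOH/CH2Cl2, 0 °C
Reagents that add atoms: none
Why: Mild acid-catalysed methanolysis should remove the secondary triethylsilyl ether well before the hindered secondary and the neopentyl primary tert-butyldimethylsilyl ethers.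

Step 20
Reactants: 28 C13 alcohol
Product: 29 C13 ketone
Conditions: Dess–Martin periodinane, CH2Cl2, rt
Reagents that add atoms: none
Why: Dess–Martin oxidation of the secondary alcohol to the C13 ketone, whose α-carbon C12 is a bridgehead and therefore cannot epimerise or move the C9=C11 alkene into conjugation.

Step 21
Reactants: 29 C13 ketone
Product: 30 C13 spiro-epoxide (C17 exo/axial, epoxide oxygen endo/equatorial)
Conditions: Me3S+ I−, KN(SiMe3)2, THF, −10 → 0 °C
Reagents that add atoms: trimethylsulfonium iodide, C[S+](C)C.[I-]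
Why: Corey–Chaykovsky epoxidation, in which the small, irreversibly adding dimethylsulfonium methylide should attack C13 from the exo (axial) face, away from the C9=C11 bridge, so that C17 ends axial and the oxygen equatorial as the target requires.

Step 22
Reactants: 30 C13 spiro-epoxide
Product: 31 16,18-bis-O-(tert-butyldimethylsilyl) botryotin E
Conditions: AcOH, CsOAc, DMF, 80 °C
Reagents that add atoms: acetic acid, CC(=O)O
Why: SN2 opening of the 2,2-disubstituted epoxide by acetate at its unsubstituted carbon C17, which leaves the C13–O bond and hence the tertiary carbinol configuration untouched.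

Step 23
Reactants: 31 16,18-bis-O-(tert-butyldimethylsilyl) botryotin E
Product: 32 botryotin E
Conditions: HF·pyridine, THF, 0 °C → rt
Reagents that add atoms: none
Why: Fluoride-mediated cleavage of both silyl ethers under mildly acidic conditions in which the primary acetate should neither migrate nor hydrolyse.

Compound list

1 | geranyl acetate, (2E)-3,7-dimethylocta-2,6-dien-1-yl acetate | CC(=O)OC/C=C(C)/CCC=C(C)C | starting material
2 | (2E,6E)-8-hydroxy-3,7-dimethylocta-2,6-dien-1-yl acetate | CC(=O)OC/C=C(\C)CC/C=C(\C)CO | intermediate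
3 | (2E,6S,7S)-6,7-epoxy-8-hydroxy-3,7-dimethyloct-2-en-1-yl acetate | CC(=O)OC/C=C(\C)CC[C@@H]1O[C@@]1(C)CO | intermediate
4 | (2E,6S,7S)-8-[(tert-butyldimethylsilyl)oxy]-6,7-epoxy-3,7-dimethyloct-2-en-1-yl acetate | CC(=O)OC/C=C(\C)CC[C@@H]1O[C@@]1(C)CO[Si](C)(C)C(C)(C)C | intermediate
5 | (2E,6S,7S)-8-[(tert-butyldimethylsilyl)oxy]-6,7-epoxy-3,7-dimethyloct-2-en-1-ol | OC/C=C(\C)CC[C@@H]1O[C@@]1(C)CO[Si](C)(C)C(C)(C)C | intermediate
6 | methanesulfonate of 5 (allylic mesylate) | CS(=O)(=O)OC/C=C(\C)CC[C@@H]1O[C@@]1(C)CO[Si](C)(C)C(C)(C)C | intermediate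
7 | (2E,6S,7S)-1-bromo-8-[(tert-butyldimethylsilyl)oxy]-6,7-epoxy-3,7-dimethyloct-2-ene (carries C6, C5, C10, C1–C4, C18–C20) | BrC/C=C(\C)CC[C@@H]1O[C@@]1(C)CO[Si](C)(C)C(C)(C)C | intermediate
8 | cyclopentane-1,3-dione | O=C1CCC(=O)C1 | starting material
9 | 2-[(phenylsulfanyl)methyl]cyclopentane-1,3-dione | O=C1CCC(=O)C1CSc1ccccc1 | intermediate
10 | acrolein (prop-2-enal) | C=CC=O | starting material
11 | 3-{2,5-dioxo-1-[(phenylsulfanyl)methyl]cyclopentyl}propanal | O=CCCC1(CSc2ccccc2)C(=O)CCC1=O | intermediate
12 | racemic exo-ketol, rac-(1R,2S,5S)-2-hydroxy-5-[(phenylsulfanyl)methyl]bicyclo[3.2.1]octane-6,8-dione (both enantiomers written) | O[C@H]1CC[C@]2(CSc3ccccc3)C(=O)C[C@H]1C2=O.O[C@@H]1CC[C@@]2(CSc3ccccc3)C(=O)C[C@@H]1C2=O | intermediate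
13 | (1R,2S,5S)-2-hydroxy-5-[(phenylsulfanyl)methyl]bicyclo[3.2.1]octane-6,8-dione (C12, C13, C8 of the target; C13–OH exo) | O[C@H]1CC[C@]2(CSc3ccccc3)C(=O)C[C@H]1C2=O | intermediate
14 | (1R,2S,5R,8R)-2,8-dihydroxy-5-[(phenylsulfanyl)methyl]bicyclo[3.2.1]octan-6-one (C13–OH exo; C16–OH syn to the C9–C11 bridge) | O[C@H]1CC[C@]2(CSc3ccccc3)C(=O)C[C@H]1[C@H]2O | intermediate
15 | 14 with the C13 hydroxyl as triethylsilyl ether | CC[Si](CC)(CC)O[C@H]1CC[C@]2(CSc3ccccc3)C(=O)C[C@H]1[C@H]2O | intermediate
16 | 14 with C13–OSiEt3 and C16–OSi(t-Bu)Me2 (configuration unchanged) | CC[Si](CC)(CC)O[C@H]1CC[C@]2(CSc3ccccc3)C(=O)C[C@H]1[C@H]2O[Si](C)(C)C(C)(C)C | intermediate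
17 | C9 hydrazone of 16 | CC[Si](CC)(CC)O[C@H]1CC[C@]2(CSc3ccccc3)C(=NN)C[C@H]1[C@H]2O[Si](C)(C)C(C)(C)C | intermediate
18 | bicyclo[3.2.1]oct-6-ene with iodine on C9 (C9=C11), C13–OSiEt3, C16–OSi(t-Bu)Me2, C8–CH2SPh | CC[Si](CC)(CC)O[C@H]1CC[C@]2(CSc3ccccc3)C(I)=C[C@H]1[C@H]2O[Si](C)(C)C(C)(C)C | intermediate
19 | C9 vinyllithium from 18 | CC[Si](CC)(CC)O[C@H]1CC[C@]2(CSc3ccccc3)C([Li])=C[C@H]1[C@H]2O[Si](C)(C)C(C)(C)C | intermediate
20 | C9 trimethylsilyl analogue of 18 (vinylsilane sulfide) | CC[Si](CC)(CC)O[C@H]1CC[C@]2(CSc3ccccc3)C([Si](C)(C)C)=C[C@H]1[C@H]2O[Si](C)(C)C(C)(C)C | intermediate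
21 | vinylsilane sulfone, 20 with C7–SO2Ph | CC[Si](CC)(CC)O[C@H]1CC[C@]2(CS(=O)(=O)c3ccccc3)C([Si](C)(C)C)=C[C@H]1[C@H]2O[Si](C)(C)C(C)(C)C | intermediate
22 | C7-lithiated sulfone from 21 | CC[Si](CC)(CC)O[C@H]1CC[C@]2(C([Li])S(=O)(=O)c3ccccc3)C([Si](C)(C)C)=C[C@H]1[C@H]2O[Si](C)(C)C(C)(C)C | intermediate
23 | coupled sulfone: 21 alkylated at C7 by the C6 carbon of 7 (C7 epimers) | CC[Si](CC)(CC)O[C@H]1CC[C@]2(C(C/C=C(\C)CC[C@@H]3O[C@@]3(C)CO[Si](C)(C)C(C)(C)C)S(=O)(=O)c3ccccc3)C([Si](C)(C)C)=C[C@H]1[C@H]2O[Si](C)(C)C(C)(C)C | intermediate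
24 | cyclisation precursor: bicyclic C9 vinylsilane with the (3S,4S)-epoxy E-C5=C10 chain on C8, C13–OSiEt3 (exo), C16–OSi(t-Bu)Me2 (syn to C9=C11), C18–OSi(t-Bu)Me2 | CC[Si](CC)(CC)O[C@H]1CC[C@]2(CC/C=C(\C)CC[C@@H]3O[C@@]3(C)CO[Si](C)(C)C(C)(C)C)C([Si](C)(C)C)=C[C@H]1[C@H]2O[Si](C)(C)C(C)(C)C | intermediate
25 | cyclisation product: tetracycle with 3β-OH, 4α-CH2OSi(t-Bu)Me2, 4β-CH3, 5α-H, 10β-CH3, C9=C11, C13–OSiEt3, C16–OSi(t-Bu)Me2 | CC[Si](CC)(CC)O[C@H]1CC[C@]23CC[C@H]4[C@](C)(CO[Si](C)(C)C(C)(C)C)[C@@H](O)CC[C@]4(C)C2=C[C@H]1[C@H]3O[Si](C)(C)C(C)(C)C | intermediate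
26 | C3 O-phenyl thionocarbonate of 25 | CC[Si](CC)(CC)O[C@H]1CC[C@]23CC[C@H]4[C@](C)(CO[Si](C)(C)C(C)(C)C)[C@@H](OC(=S)Oc5ccccc5)CC[C@]4(C)C2=C[C@H]1[C@H]3O[Si](C)(C)C(C)(C)C | intermediate
27 | 3-deoxy tetracycle (C3 methylene) | CC[Si](CC)(CC)O[C@H]1CC[C@]23CC[C@H]4[C@](C)(CO[Si](C)(C)C(C)(C)C)CCC[C@]4(C)C2=C[C@H]1[C@H]3O[Si](C)(C)C(C)(C)C | intermediate
28 | C13 alcohol (exo OH), C16 and C18 silyl ethers | O[C@H]1CC[C@]23CC[C@H]4[C@](C)(CO[Si](C)(C)C(C)(C)C)CCC[C@]4(C)C2=C[C@H]1[C@H]3O[Si](C)(C)C(C)(C)C | intermediate
29 | C13 ketone, C16 and C18 silyl ethers | O=C1CC[C@]23CC[C@H]4[C@](C)(CO[Si](C)(C)C(C)(C)C)CCC[C@]4(C)C2=C[C@H]1[C@H]3O[Si](C)(C)C(C)(C)C | intermediate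
30 | C13 spiro-epoxide (C17 exo, oxygen endo) | C1O[C@@]12CC[C@]34CC[C@H]5[C@](C)(CO[Si](C)(C)C(C)(C)C)CCC[C@]5(C)C3=C[C@H]2[C@H]4O[Si](C)(C)C(C)(C)C | intermediate
31 | 16,18-bis-O-(tert-butyldimethylsilyl) botryotin E | CC(=O)OC[C@@]1(O)CC[C@]23CC[C@H]4[C@](C)(CO[Si](C)(C)C(C)(C)C)CCC[C@]4(C)C2=C[C@H]1[C@H]3O[Si](C)(C)C(C)(C)C | intermediate
32 | botryotin E | CC(=O)OC[C@@]1(O)CC[C@]23CC[C@H]4[C@](C)(CO)CCC[C@]4(C)C2=C[C@H]1[C@H]3O | target

Total step count: 23
Longest linear sequence: 18 steps (steps 6–23, from cyclopentane-1,3-dione)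

Steps most likely to fail

Step 16. The C10 cation may lose a proton, or the opened epoxide may rearrange, before C9 is reached on its exo face, which lies next to the syn C16 silyl ether. The fallback separates the two closures and gives ring B its own initiator. Setting out from 24, ring A alone would be closed with MeAlCl2 in the presence of 2,6-di-tert-butyl-4-methylpyridine, so that the C10 cation is deprotonated to the ring-A exocyclic alkene F1 (C4–C5 closed, 3β-OH, C10=C20 methylene, vinylsilane intact). In a second operation F1 would be treated with SnCl4 and a simple phenol as proton source in CH2Cl2 at −78 °C. Protonation at C20 regenerates the tertiary C10 cation, now free of the competing epoxide chemistry, and a proton-initiated olefin–vinylsilane cyclisation closes ring B with loss of silicon. The trans ring fusion would rest on the chair preference of this closure and would have to be confirmed. The route is rejoined at 25.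

Step 8. Acyl transfer at the hindered axial C13 hydroxyl may be slow or poorly enantioselective. The fallback resolves through covalent diastereomers. Setting out from 12, the racemate would be reduced under the conditions of step 9 to the racemic diol F2. Its less hindered C13 hydroxyl would be esterified with (S)-O-methylmandelic acid (DCC, DMAP, CH2Cl2), and the two diastereomeric esters separated by chromatography or crystallisation. The (S)-O-methylmandelate F3 of the (1R,2S,5R,8R)-diol is kept, and the diastereomeric (S)-O-methylmandelate F4 of the enantiomeric diol is set aside. Methanolysis of F3 (K2CO3, MeOH) returns to the route at 14.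

Step 21. The ylide may approach C13 from the endo face, or act as a base and enolise the ketone toward C14, giving the wrong C13 epimer or returning ketone. The fallback places oxygen, not carbon, on the more accessible face. Setting out from 29, Wittig methylenation (Ph3P=CH2, THF) would give the C13 exocyclic alkene F4a, written below as F5. Dihydroxylation with OsO4 (cat.) and N-methylmorpholine N-oxide should occur at this unhindered 1,1-disubstituted alkene, not at the shielded C9=C11, and from the same face that misled the ylide, giving the C13,C17-diol F6 with the tertiary hydroxyl endo. Selective acetylation of the primary hydroxyl (Ac2O, pyridine, 0 °C) returns to the route at 31. In this paragraph the alkene is the C13 methylene compound F5 and the diol is the C13,C17-diol F6.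

Further compounds

F1 | step 16 | ring-A exocyclic alkene: 24 with C4–C5 closed, 3β-OH, C10=C20 methylene, vinylsilane intact | CC[Si](CC)(CC)O[C@H]1CC[C@]2(CC[C@@H]3C(=C)CC[C@H](O)[C@@]3(C)CO[Si](C)(C)C(C)(C)C)C([Si](C)(C)C)=C[C@H]1[C@H]2O[Si](C)(C)C(C)(C)C
F2 | step 8 | racemic diol, rac-(1R,2S,5R,8R)-2,8-dihydroxy-5-[(phenylsulfanyl)methyl]bicyclo[3.2.1]octan-6-one | O[C@H]1CC[C@]2(CSc3ccccc3)C(=O)C[C@H]1[C@H]2O.O[C@@H]1CC[C@@]2(CSc3ccccc3)C(=O)C[C@@H]1[C@@H]2O
F3 | step 8 | (S)-O-methylmandelate at C13–O of the (1R,2S,5R,8R)-diol | CO[C@H](C(=O)O[C@H]2CC[C@]3(CSc4ccccc4)C(=O)C[C@H]2[C@H]3O)c1ccccc1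
F4 | step 8 | (S)-O-methylmandelate at C13–O of the enantiomeric (1S,2R,5S,8S)-diol | CO[C@H](C(=O)O[C@@H]2CC[C@@]3(CSc4ccccc4)C(=O)C[C@@H]2[C@@H]3O)c1ccccc1
F5 | step 21 | C13 methylene compound (C13=C17), C16 and C18 silyl ethers | C=C1CC[C@]23CC[C@H]4[C@](C)(CO[Si](C)(C)C(C)(C)C)CCC[C@]4(C)C2=C[C@H]1[C@H]3O[Si](C)(C)C(C)(C)C
F6 | step 21 | C13,C17-diol (C13–OH endo, C17 exo), C16 and C18 silyl ethers | OC[C@@]1(O)CC[C@]23CC[C@H]4[C@](C)(CO[Si](C)(C)C(C)(C)C)CCC[C@]4(C)C2=C[C@H]1[C@H]3O[Si](C)(C)C(C)(C)C
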